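The amber and green runs are what I have for the grey flask.

| flask | X | L | G | time |
|---|---|---|---|---|
| amber | 0.150 M | 0.180 M | 0.00300 M |  |
| green | 0.0750 M | 0.180 M | 0.00300 M |  |
| grey | 0.150 M | 0.360 M | 0.00600 M | 4.4 h |

- amber run (time / h: [Q] / M): 0.25: 0.0039; 0.76: 0.0138; 1.5: 0.0329; 2.3: 0.0566; 3.3: 0.0815; 4.4: 0.0991
- green run (time / h: [Q] / M): 0.25: 0.0016; 0.76: 0.0056; 1.5: 0.0124; 2.3: 0.0204; 3.3: 0.0305; 4.4: 0.0413

(readings scatter by 4 × 10⁻⁴ M)

- Overall: X + L -> Q, with G as catalyst.
- Constant volume, constant temperature.
- An order is taken over about fifteen percent of the charge, up and down.

- how the opening rate goes with [X] round the charge of the amber run: the exponent of the rate at two percent of X gone to Q (one fixed amount of Q, the same in the runs compared)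
- Q in the grey run at 4.4 h, as a share of the X charged

In the amber run the rate divided by cX·cL does not hold still: up to the first reading it reads 0.578 /M/h, and between the last two readings it reads 2.99 /M/h. I read this as Q helping to make Q, which is autocatalysis. I sum up a run in one number, 2.13 /M/h for amber. This is the run coefficient, the single constant k in rate = k·cX·cL that, integrated from the charge, reaches the measured cQ at that time. The green run, with less Q made, gives 1.17 /M/h, which is less than amber's.

The grey flask has amber's cX with twice the cL and twice the cG. In one extreme Q gives no help and the opening value doubles with cG, an order I assume. That makes 1.16 /M/h and a share of 76.6 %. In the other extreme amber's late value holds from the start, and the share is 96.2 %. With that assumed opening value above amber's, I expect at least amber's coefficient in the grey flask, which gives 91.3 %. I commit to the range from there up to my high extreme.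

The forecast gives an exponent in cX of 1.03 (0.85 to 1.2) round the amber charge and a grey share of 98 % (85 % to 100 %), noting that “both runs fall on one curve against Q, not against time”. Its central share stands above my range.

The result is an exponent of 1.0 round the amber charge and a grey share of 91.5 % at 4.4 h, which is 6.5 percentage points under the forecast.

    2 G ⇌ G2, settled at all times (18600 /M)
    G2 + X + L → Q + G2 (363.6 /M²/h)
    X + L + Q → 2 Q (38.16 /M²/h)
    Q → Gy (0.02542 /h)

As a run coefficient, the grey 91.5 % is 2.14 /M/h, close to amber's 2.13 /M/h. The simulated grey run without the step in which Q makes more Q ends at 67.9 %, a coefficient of 0.870 /M/h, which is under my low extreme. That step is what lifts the grey flask, and it is worth 24 points of the share at 4.4 h.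

(The readings come from a simulation for substances that don't exist, noise included.)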